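The data are simulated from invented constants; the scatter is artificial.

At a small charge, [Q] = 1 M at the start, the teal run reaches by 1.00 h a mixture that changes slowly afterwards, so the flask needs a number for that slow change.

| flask | Q | remark | time |
|---|---|---|---|
| teal | 1 M | run made earlier |  |
| flask | 2.0 M |  | 6.0 h |

teal run (percent of the Q charged)

| time / h | L / % | G / % | Q / % | J / % |
|---|---|---|---|---|
| 1.00 | 75.4 | 2.5 | 14.2 | 9.4 |
| 2.00 | 73.3 | 4.2 | 14.0 | 8.7 |
| 3.00 | 72.3 | 6.2 | 13.4 | 8.1 |
| 4.00 | 70.7 | 8.1 | 13.4 | 8.5 |
| 5.00 | 69.9 | 10.3 | 12.2 | 8.1 |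
| 6.00 | 67.9 | 10.9 | 12.7 | 7.9 |
| 8.00 | 65.6 | 15.1 | 12.8 | 7.5 |

(each reading ± 0.3 percentage points)

- reactions considered so far: J <-> G; Q <-> J; Q <-> L

- where most of what was charged as Q, at 6.0 h is found (J / Q / G / L)
- the largest share itself, whichever of these holds it, in percent of the Q charged

Does the flask's charge, twice the teal one, matter? Each step as written has one reactant. If each is first order, percentages do not follow the charge, but a single charge cannot test that.

What stays nearly constant? Call L, Q and J together the pool. In the teal run it stands at 99.0% at 1.00 h and 85.9% at 8.00 h, and L is 76.2% and 76.4% of it. So the pool behaves as a pre-equilibrium whose proportions can be frozen.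

How fast does it shrink? The drain constant, the fractional loss of the pool per hour, is 0.0203 /h. My reckoning carries L to 6.0 h at 68.1%, larger than any teal reading of G, Q or J then, so L holds the most.

The forecast gives L at 68%, and on the untested order it says: “L stays largest either way”.

The flask gives L at 68.2%.

    J ⇌ G (K = 14.0, k = 0.00390 /min)
    Q ⇌ J (K = 0.670, k = 0.0330 /min)
    Q ⇌ L (K = 5.40, k = 0.150 /min)

In the flask, half of the turnover of Q to L was done by 0.0516 h, and L already stood at 74.2% at 0.600 h. G stood at 1.47% at that moment, and the net turnover of J to G, counted from the start up to 6.0 h, was 11.4%. Between 3.00 h and 6.0 h the flask's own pool shrinks at 0.0191 /h. For the neighbour flask read at 2.5 h, the drain constant gives L as 73.1%, and that flask holds 73.0%.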